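Set Thursday's run beside Sunday's and compare their rates up to the first reading.

all flasks: Z 26 mM (held)

| run | J | remark | time |
|---|---|---|---|
| Thursday's | 0.54 M | run made earlier |  |
| Sunday's | 1.2 M | run made earlier |  |
| flask | 0.80 M |  | 5.0 d |

| run | time / d | G / % | J / % |
|---|---|---|---|
| Thursday's | 0.333 | 11.5 | 12.0 |
| Thursday's | 0.833 | 14.5 | 0.6 |
| Thursday's | 1.67 | 15.2 | 0.5 |
| Thursday's | 2.50 | 15.4 | 0.1 |
| Thursday's | 4.00 | 14.7 | 0.4 |
| Thursday's | 5.00 | 14.9 | 0 |
| Thursday's | 6.00 | 15.3 | 0.1 |
| Sunday's | 0.333 | 6.2 | 10.2 |
| Sunday's | 0.833 | 8.8 | 0.5 |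
| Sunday's | 1.67 | 8.4 | 0 |
| Sunday's | 2.50 | 9.3 | 0 |
| Sunday's | 4.00 | 8.2 | 0 |
| Sunday's | 5.00 | 8.7 | 0.2 |
| Sunday's | 6.00 | 9.1 | 0.5 |

(readings scatter by 0.5 percentage points)

- percent here means J units held: one D or Q counts as two
- at the start none of X is dissolved
- candidate steps: Z <-> X; J + X -> G; J -> L; J + G -> D; 2 J -> Q

- the G standing at 5.0 d, as a percentage of the J charged
- the change that raises the amount of G at 5.0 d, in percent of the J charged most ("none" if none brings more than 2 percentage points) (zeta / delta / none)
- amount of G at 5.0 d, in percent of the J charged, after zeta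

- zeta: doubling the saturation concentration of Z, all else as stated
- delta: doubling the transfer coefficient of Z, all else as stated

Up to 0.333 d, Thursday's flask lost J at 1.43 M/d and made G at 0.186 M/d. Sunday's flask lost J at 3.24 M/d and made G at 0.223 M/d. The charge rose by a factor 2.22, the J rate by 2.27, the G rate by 1.20.

So I took the J rate as proportional to J and the G rate as steady. As J fell, G's share of the J consumed, its selectivity, then grew. That drift integrates to a logarithm: with Z held as in these runs, I expected each e-fold of charge to add a fixed molarity of G, which I called the G step.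

From 1.67 d on, the G readings wandered within their scatter. Their means gave 0.0815 M on Thursday and 0.105 M on Sunday, so the step read as 0.0292 M. For the flask at 0.80 M, I reckoned 0.0930 M of G, which is 11.6% of its charge.

The forecast, holding that "G barely follows J", gave 11.9%, chose zeta, and put G after it at 21.5%.

The flask gave 11.8%. The best change was zeta, which added 8.1 percentage points and reached 19.9%, while delta added 4.3 points.

    Z ⇌ X, rate k1*(csat - [X]) (kL = 0.610 /h)
    J + X → G (k = 4.40 /M/h)
    J → L (k = 0.180 /h)
    J + G → D (k = 0.0400 /M/h)
    2 J → Q (k = 0.0900 /M/h)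

The neighbouring flask held 2.0 M of J, with all else unchanged. The same step put its G at 0.120 M, or 6.00% of its charge. The simulation gave 6.00%, which is 0.120 M, with 0% of its J left. Its molarity of G stood higher than the 0.0941 M of the flask at 0.80 M, but on a smaller share of the charge, 6.00% against 11.8%.

All runs come from a simulation with made-up constants; the scatter is artificial.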